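Labdane numbering is used throughout. Ring A is C1–C5 and C10, ring B is C5–C10. C17 is the exocyclic methylene carbon, C18 and C19 are the methyls on C4, and C20 is the methyl on C10. The side chain is C11–C16.

## Analysis of the target

Haterumaimide G (23) is a trans-decalin. C11H2 links it to a secondary carbinol (C12) and a free N–H succinimide (C13–C16, N).

It has six stereocentres, (2S,5S,9S,10R,12S,13R):
- **C10** carries an axial β-methyl (C20).
- **C5 and C9** both carry α-hydrogens, so C11 is equatorial.
- **C2** carries an equatorial α-chlorine.
- **C12 and C13** form a syn-aldol pair that lies too far from the rings to be controlled by them.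

C2 sits between two CH2 groups (C1 and C3) and is 1,3-related to the quaternary carbons C4 and C10. No neighbouring function can direct the introduction of the chlorine.

The sensitive unit is the β,γ-unsaturated ketone C6(=O)–C7H2–C8(=C17H2). Acid or base moves the double bond into conjugation, and C5 next to the carbonyl is epimerisable. The secondary chloride can eliminate. The β-hydroxy imide can undergo retro-aldol cleavage or dehydration.

The route is built on the following feature. Ring B is a 3-methylenecyclohexanone in which the C6 carbonyl is para to C9, and C9 is bonded to the quaternary C10. Written as its C5=C6 enol ether, ring B is the exact retron of a [4+2] union. The diene is the 2-oxydiene C10=C5–C6(O)=C7, and the dienophile is the conjugated double bond C8=C9 of an allene C17=C8=C9.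

The hard parts are three:
- forming C10 beside the neopentyl C5/C4 region;
- relating the remote C2 to C10;
- keeping the C8=C17 bond in place to the end.

## Retrosynthetic reasoning

**C5–H.** 23 is traced back to its C5=C6 tert-butyldimethylsilyl enol ether 22. The ketone then appears only in the last step, so the labile β,γ-enone never meets the reagents of the end game. The forward reaction has to protonate C5 from the α face.

**N–C16 and C12–C13.** The imide ring of 22 is opened at N–C16, which leads to the acyl-oxazolidinone 20 with C15 as a nitrile. Neutral hydration gives amide 21, whose nitrogen displaces the auxiliary. The syn C12/C13 pair of 20 is cut at C12–C13 into aldehyde 14 and the chiral imide 18, which is made from 15 and 16. This is the only place where the two remote centres can be set together by a reagent.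

**C11–C12.** Aldehyde 14 is shortened by one carbon to aldehyde 12, which comes from alcohol 11 and ester 10. This homologation is the price for placing the activating carbonyl of the key step on C11. It has to run without acid so that the enol silane survives.

**C7–C8 and C9–C10 (key).** Both bonds of ring B in 10 are cut at once, which gives the monocyclic silyloxydiene 8 and the C4 allenoate 9. In the forward direction one operation creates:
- ring B;
- the quaternary C10 and the stereocentre C9;
- the exocyclic C8=C17 bond;
- the regiodefined masked C6 ketone.

The precursor 8 has one ring and one stereocentre.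

**C5–C6 and C6–C7.** Diene 8 is the enol silane of methyl ketone 7. The acetyl group of 7 is removed by a carbonylative coupling transform, which leads to enol triflate 6. Triflate 6 comes from ketone 4 through enolate 5. Only one α-position of 4 bears hydrogen, so the regiochemistry is fixed.

**C2–Cl and the first stereocentre.** The chloride of 4 comes from alcohol 3 with inversion. Alcohol 3 comes from allylic alcohol 2 by directed hydrogenation. Alcohol 2 comes from the achiral, cheap enedione 1 by catalytic asymmetric reduction of its accessible carbonyl. All ring-A carbons of 23 are already present in 1. This one catalytic stereocentre is relayed to C10, C9 and C5.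

## Alternatives that were turned down

Alternative 1: the textbook semisynthesis.
- **Disconnection:** C12–C13 (aldol) and C2–Cl, on the intact decalin of (+)-sclareolide A1.
- **Forward key step:** a sterically governed radical C2–H chlorination to 2α-chlorosclareolide A2.
- **Why turned down:**
  - The chiral pool supplies C5, C9 and C10 but nothing at C6. C6 is an unactivated methylene with no handle.
  - After chlorination the most reactive C–H bonds are not at C6. Once the C8=C17 bond is in place, oxidation would go to the allylic C7.
  - The chlorination cannot tolerate the alkene, so the order of events is forced.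
  - Reshaping the lactone into alkene and aldehyde costs several redox steps. The 6-oxo-8(17)-ene unit, the real problem, stays unsolved.

Alternative 2: biomimetic bicyclisation.
- **Disconnection:** C4–C5 and C9–C10.
- **Forward key step:** a cationic polyene cyclisation of the acyclic chloro trienone allylsilane A3, ended by loss of silicon to give C8=C17.
- **Why turned down:**
  - The C5=C10 alkene of A3 is conjugated with the C6 carbonyl. C5 is therefore an enone α-carbon and cannot capture a C4 cation.
  - With C6 reduced to an ether, that position becomes allylic and ionisable.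
  - The C2–Cl bond is allylic to the initiating C3=C4 alkene and should ionise before that alkene is protonated.
  - A3 also needs two geometrically defined trisubstituted alkenes.

Alternative 3: chloride-terminated closure of ring A.
- **Disconnection:** C3–C4 and C2–Cl.
- **Forward key step:** a Lewis acid activates the isopropylidene ketone A4 at its β-carbon C4. The allyl group on C10 attacks through C3, and the C2 cation takes up chloride equatorially.
- **Attraction:** the C–Cl bond, ring A and the C2 configuration would arise together.
- **Why turned down:**
  - A monosubstituted alkene is a poor nucleophile and must pass through a secondary cation.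
  - The 1,1-disubstituted C8=C17 alkene in the same molecule is more nucleophilic and can reach C4, so C8 would have to be masked.
  - The acid needed would move the β,γ double bond.
  - A4 already holds the vicinal C9/C10 pair with the quaternary centre, so the precursor is hardly simpler than the product.

Key step: step 7

Remark on the chemistry: the sense of induction in step 1 is assigned by analogy with aryl and alkenyl ketones. Both enantiomers of the catalyst are commercial, so the required (R)-alcohol is accessible in either case.

## Steps

Step 1
Reactants: 1 ketoisophorone (2,6,6-trimethylcyclohex-2-ene-1,4-dione)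
Product: 2 (R)-4-hydroxy-2,6,6-trimethylcyclohex-2-en-1-one
Conditions: RuCl(p-cymene)[(R,R)-TsDPEN] (0.5 mol %), i-PrOH, rt
Reagents that add atoms: none
Why: Noyori-type asymmetric transfer hydrogenation; the C4 carbonyl between CH= and CH2 is far more accessible than the C1 carbonyl between C(CH3)= and C(CH3)2, and the alkenyl side plays the role of the aryl group of aryl ketones, so the (R,R)-catalyst should give the (R)-carbinol, the only stereocentre of the ring system that is set by catalysis.

Step 2
Reactants: 2 (R)-4-hydroxy-2,6,6-trimethylcyclohex-2-en-1-one
Product: 3 (4S,6S)-4-hydroxy-2,2,6-trimethylcyclohexan-1-one (OH and 6-CH3 trans)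
Conditions: [Ir(cod)(PCy3)(py)]PF6 (2 mol %), H2 (1 atm), CH2Cl2, 0 °C to rt
Reagents that add atoms: none
Why: Hydroxyl-directed homogeneous hydrogenation; the cationic iridium centre binds the OH and delivers H2 to the same face, which places the C6 methyl trans to OH and leaves the OH axial in the chair with equatorial methyl, the best geometry for step 3; C6 becomes sp2 again in step 4, so its epimer is also productive.

Step 3
Reactants: 3 (4S,6S)-4-hydroxy-2,2,6-trimethylcyclohexan-1-one
Product: 4 (4R,6S)-4-chloro-2,2,6-trimethylcyclohexan-1-one (Cl and 6-CH3 cis, both equatorial)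
Conditions: PPh3, CCl4, CH2Cl2, 0 to 40 °C
Reagents that add atoms: carbon tetrachloride ClC(Cl)(Cl)Cl
Why: Appel reaction; chloride displaces the axial oxyphosphonium group by SN2 with inversion, helped by relief of its 1,3-diaxial contact with one C2 methyl, and gives the equatorial chloride with the absolute configuration of C2 (labdane numbering) of 23; the hindered ketone is inert.

Step 4
Reactants: 4 (4R,6S)-4-chloro-2,2,6-trimethylcyclohexan-1-one
Product: 6 (R)-4-chloro-2,6,6-trimethylcyclohex-1-en-1-yl trifluoromethanesulfonate, via lithium (R)-4-chloro-2,6,6-trimethylcyclohex-1-en-1-olate 5 (not isolated)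
Conditions: LDA, THF, −78 °C; PhNTf2, −78 to 0 °C
Reagents that add atoms: N-phenylbis(trifluoromethanesulfonimide) O=S(=O)(C(F)(F)F)N(c1ccccc1)S(=O)(=O)C(F)(F)F; lithium diisopropylamide [Li+].CC(C)[N-]C(C)C (Li in 5 only)
Why: Only C6 carries an α-hydrogen (axial and well aligned), so enolisation is regiospecific and O-sulfonylation gives the tetrasubstituted enol triflate; at low temperature the equatorial C–Cl bond is not aligned for 1,3-displacement by the enolate.

Step 5
Reactants: 6 (R)-4-chloro-2,6,6-trimethylcyclohex-1-en-1-yl trifluoromethanesulfonate
Product: 7 (R)-1-(4-chloro-2,6,6-trimethylcyclohex-1-en-1-yl)ethan-1-one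
Conditions: Pd(PPh3)4 (5 mol %), Me4Sn, LiCl, CO (1 atm), DMF, 60 °C
Reagents that add atoms: carbon monoxide [C-]#[O+]; tetramethyltin C[Sn](C)(C)C
Why: Carbonylative Stille coupling; oxidative addition to the alkenyl triflate, CO insertion and methyl transfer from tin form the C5–C6 and C6–C7 bonds, and the unactivated secondary chloride does not add to Pd(0) under these conditions.

Step 6
Reactants: 7 (R)-1-(4-chloro-2,6,6-trimethylcyclohex-1-en-1-yl)ethan-1-one
Product: 8 (R)-tert-butyl{[1-(4-chloro-2,6,6-trimethylcyclohex-1-en-1-yl)ethenyl]oxy}dimethylsilane
Conditions: TBSOTf, Et3N, CH2Cl2, 0 °C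
Reagents that add atoms: tert-butyldimethylsilyl trifluoromethanesulfonate CC(C)(C)[Si](C)(C)OS(=O)(=O)C(F)(F)F
Why: Soft enolisation and O-silylation; the acetyl CH3 is the only α-position, and γ-deprotonation is disfavoured because the carbonyl is twisted out of conjugation with the tetrasubstituted ring alkene, so the cross-conjugated 2-silyloxydiene should form.

Step 7
Reactants: 8 (R)-tert-butyl{[1-(4-chloro-2,6,6-trimethylcyclohex-1-en-1-yl)ethenyl]oxy}dimethylsilane; 9 ethyl buta-2,3-dienoate
Product: 10 ethyl (1S,7S,8aR)-4-(tert-butyldimethylsilyloxy)-7-chloro-5,5,8a-trimethyl-2-methylidene-1,2,3,5,6,7,8,8a-octahydronaphthalene-1-carboxylate (labdane locants: 2α-Cl, 9α-H, 10β-CH3, C5=C6 enol silane, C8=C17, C11 ester)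
Conditions: Tf2NH (5 mol %), CH2Cl2, −78 to −20 °C; Et3N quench
Reagents that add atoms: none
Why: The silyl triflimide formed in situ activates the ester of 9; the unhindered C7 terminus of the diene (largest HOMO coefficient) attacks the central allene carbon C8 (largest LUMO coefficient) and C9 then closes on C10 in a strongly asynchronous [4+2], which in the stepwise limit is a Mukaiyama–Michael addition followed by a 6-(enolexo)-endo-trig Michael closure. The closest known reaction types are the acid-catalysed (4+2) cycloadditions of hindered 2-silyloxydienes with unsaturated esters and the Diels–Alder reactions of allenoates at their conjugated double bond. Ring B is the only ring closed; closure on C6 (four-membered) is reversible for such a donor–acceptor pair and closure through C17 (eight-membered) is out of reach, so the six-membered ring is the sink. Regiochemistry follows the para rule (C6–OSi para to the ester-bearing C9) and is reinforced by the alkyl groups on C10. C10 is controlled by C2: addition to the α face lets ring A develop into the chair with equatorial chlorine, whereas addition to the β face forces chlorine axial and syn to both the C4 and the C10 methyl groups (or ring A into a boat), and the late transition state for forming a quaternary centre should feel much of this penalty. C9 is controlled by the exo orientation of the ester: the endo slot lies under ring A against the axial α-hydrogens on C1 and C3 and the α-methyl on C4 and takes the hydrogen, so the ester ends cis to C20, i.e. β and equatorial. The distal allene bond survives as C8=C17, the enol silane is formed regiospecifically at C5=C6, and it is too hindered to react with a second molecule of 9. The step therefore needs site, regio, exo and facial selectivity, secured in turn by conjugation in 9, by the C6 oxygen, by the bulk of ring A and by the Cl/CH3 1,3-diaxial clash.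

Step 8
Reactants: 10 the Diels–Alder adduct (C11 ethyl ester)
Product: 11 [(1S,7S,8aR)-4-(tert-butyldimethylsilyloxy)-7-chloro-5,5,8a-trimethyl-2-methylidene-1,2,3,5,6,7,8,8a-octahydronaphthalen-1-yl]methanol
Conditions: DIBAL-H (2.5 equiv), CH2Cl2, −78 to 0 °C; aq. Rochelle salt
Reagents that add atoms: none
Why: Hydride reduction of the ester to the primary alcohol; the enol silane, both alkenes and the alkyl chloride are inert to DIBAL-H at low temperature and C9 is not touched.

Step 9
Reactants: 11 the C11 primary alcohol
Product: 12 (1S,7S,8aR)-4-(tert-butyldimethylsilyloxy)-7-chloro-5,5,8a-trimethyl-2-methylidene-1,2,3,5,6,7,8,8a-octahydronaphthalene-1-carbaldehyde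
Conditions: Dess–Martin periodinane, NaHCO3, CH2Cl2, 0 °C
Reagents that add atoms: none
Why: Dess–Martin oxidation under buffered, non-basic conditions, chosen to avoid epimerisation at C9 and migration of the C8=C17 bond into conjugation with the new aldehyde.

Step 10
Reactants: 12 the C11 aldehyde
Product: 14 2-[(1S,7S,8aR)-4-(tert-butyldimethylsilyloxy)-7-chloro-5,5,8a-trimethyl-2-methylidene-1,2,3,5,6,7,8,8a-octahydronaphthalen-1-yl]acetaldehyde, via the (E)-C11=C12 alkenyl pinacol boronate 13 (not isolated)
Conditions: CH2(Bpin)2, LiTMP (TMP, n-BuLi), THF, 0 °C; 12, −78 °C to rt; then NaBO3·4H2O, THF/H2O, rt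
Reagents that add atoms: bis[(pinacolato)boryl]methane CC1(C)OB(CB2OC(C)(C)C(C)(C)O2)OC1(C)C; sodium perborate [Na+].[O-]OB=O
Why: Boron–Wittig olefination followed by oxidation of the alkenylboronate; the gem-diboryl carbanion adds to the aldehyde, syn B–O elimination gives 13, and perborate turns C–B into the enol, which tautomerises to the homologated aldehyde; the one-carbon homologation is free of acid, so the enol silane survives, and the geometry of 13 is irrelevant.

Step 11
Reactants: 15 (R)-4-benzyloxazolidin-2-one; 16 3-cyanopropanoic acid
Product: 18 (R)-4-(4-benzyl-2-oxooxazolidin-3-yl)-4-oxobutanenitrile, via 3-cyanopropanoic pivalic anhydride 17 (not isolated)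
Conditions: PivCl, Et3N, THF, −20 °C; then 15, LiCl, rt
Reagents that add atoms: pivaloyl chloride CC(C)(C)C(=O)Cl (atoms in 17 only)
Why: Mixed-anhydride N-acylation of the oxazolidinone under LiCl/Et3N conditions; the nitrogen attacks the less hindered carbonyl of 17 and pivalate leaves.

Step 12
Reactants: 18 (R)-4-(4-benzyl-2-oxooxazolidin-3-yl)-4-oxobutanenitrile; 14 the C12 aldehyde
Product: 20 (R)-4-benzyl-3-{(2R,3S)-2-(cyanomethyl)-3-hydroxy-4-[(1S,7S,8aR)-4-(tert-butyldimethylsilyloxy)-7-chloro-5,5,8a-trimethyl-2-methylidene-1,2,3,5,6,7,8,8a-octahydronaphthalen-1-yl]butanoyl}oxazolidin-2-one, via the (Z)-dibutylboron enolate of 18 19 (not isolated)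
Conditions: 18, Bu2BOTf, Et3N, CH2Cl2, −78 to 0 °C; 14, −78 to 0 °C; pH 7 buffer, MeOH, H2O2, 0 °C
Reagents that add atoms: dibutylboron trifluoromethanesulfonate CCCCB(CCCC)OS(=O)(=O)C(F)(F)F (atoms in 19 only)
Why: Evans syn-aldol reaction; the Z-boron enolate reacts through a chair Zimmerman–Traxler transition state with the auxiliary dipole opposed, and the (R)-benzyl group shields one enolate face, which should give the (12S,13R) syn pair; 14 has no α-stereocentre, so the reagent decides, and the nitrile, the chloride and the hindered enol silane are spectators.

Step 13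
Reactants: 20 the syn-aldol adduct
Product: 22 (R)-3-{(S)-1-hydroxy-2-[(1S,7S,8aR)-4-(tert-butyldimethylsilyloxy)-7-chloro-5,5,8a-trimethyl-2-methylidene-1,2,3,5,6,7,8,8a-octahydronaphthalen-1-yl]ethyl}pyrrolidine-2,5-dione, via the C15 primary amide of 20 21 (not isolated)
Conditions: [PtH(PMe2OH)(PMe2O)2H] (5 mol %), EtOH/H2O 4:1, 75 °C
Reagents that add atoms: water O
Why: Neutral platinum-catalysed nitrile hydration followed by intramolecular N-acylation; the amide nitrogen of 21 attacks the activated exocyclic carbonyl C16 in a 5-exo-trig mode and expels the auxiliary, so the imide forms without acid or base and C12 and C13 are untouched.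

Step 14
Reactants: 22 the silyl enol ether of the target
Product: 23 haterumaimide G
Conditions: TBAF, AcOH (1:1.5), THF, 0 °C
Reagents that add atoms: none
Why: Fluoride cleaves the Si–O bond and the enol(ate) is protonated at C5 by acetic acid from the α face, because the β face is covered by the axial methyls on C4 and C10 and axial protonation leads straight to the chair–chair trans-decalin, which is also the more stable epimer; the buffer keeps the medium from enolising the new ketone toward C7.

## Compound list

1 | ketoisophorone (2,6,6-trimethylcyclohex-2-ene-1,4-dione) | CC1=CC(=O)CC(C)(C)C1=O | starting material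
2 | (R)-4-hydroxy-2,6,6-trimethylcyclohex-2-en-1-one | CC1=C[C@H](O)CC(C)(C)C1=O | intermediate
3 | (4S,6S)-4-hydroxy-2,2,6-trimethylcyclohexan-1-one | C[C@H]1C[C@H](O)CC(C)(C)C1=O | intermediate
4 | (4R,6S)-4-chloro-2,2,6-trimethylcyclohexan-1-one | C[C@H]1C[C@@H](Cl)CC(C)(C)C1=O | intermediate
5 | lithium (R)-4-chloro-2,6,6-trimethylcyclohex-1-en-1-olate | [Li+].CC1=C([O-])C(C)(C)C[C@H](Cl)C1 | intermediate
6 | (R)-4-chloro-2,6,6-trimethylcyclohex-1-en-1-yl trifluoromethanesulfonate | CC1=C(OS(=O)(=O)C(F)(F)F)C(C)(C)C[C@H](Cl)C1 | intermediate
7 | (R)-1-(4-chloro-2,6,6-trimethylcyclohex-1-en-1-yl)ethan-1-one | CC1=C(C(C)=O)C(C)(C)C[C@H](Cl)C1 | intermediate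
8 | (R)-tert-butyl{[1-(4-chloro-2,6,6-trimethylcyclohex-1-en-1-yl)ethenyl]oxy}dimethylsilane | CC1=C(C(=C)O[Si](C)(C)C(C)(C)C)C(C)(C)C[C@H](Cl)C1 | intermediate
9 | ethyl buta-2,3-dienoate | C=C=CC(=O)OCC | starting material
10 | Diels–Alder adduct, C11 ethyl ester (2α-Cl, 9α-H, 10β-CH3, 6-OTBS-5-ene, 8(17)-ene) | C=C1CC(O[Si](C)(C)C(C)(C)C)=C2C(C)(C)C[C@H](Cl)C[C@]2(C)[C@H]1C(=O)OCC | intermediate
11 | C11 primary alcohol | C=C1CC(O[Si](C)(C)C(C)(C)C)=C2C(C)(C)C[C@H](Cl)C[C@]2(C)[C@H]1CO | intermediate
12 | C11 aldehyde | C=C1CC(O[Si](C)(C)C(C)(C)C)=C2C(C)(C)C[C@H](Cl)C[C@]2(C)[C@H]1C=O | intermediate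
13 | (E)-C11=C12 alkenyl pinacol boronate | C=C1CC(O[Si](C)(C)C(C)(C)C)=C2C(C)(C)C[C@H](Cl)C[C@]2(C)[C@H]1/C=C/B3OC(C)(C)C(C)(C)O3 | intermediate
14 | C12 aldehyde | C=C1CC(O[Si](C)(C)C(C)(C)C)=C2C(C)(C)C[C@H](Cl)C[C@]2(C)[C@H]1CC=O | intermediate
15 | (R)-4-benzyloxazolidin-2-one | O=C1N[C@H](Cc2ccccc2)CO1 | starting material
16 | 3-cyanopropanoic acid | N#CCCC(=O)O | starting material
17 | 3-cyanopropanoic pivalic anhydride | N#CCCC(=O)OC(=O)C(C)(C)C | intermediate
18 | (R)-4-(4-benzyl-2-oxooxazolidin-3-yl)-4-oxobutanenitrile | N#CCCC(=O)N1[C@H](Cc2ccccc2)COC1=O | intermediate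
19 | (Z)-dibutylboron enolate of 18 | N#CC/C=C(\OB(CCCC)CCCC)N1[C@H](Cc2ccccc2)COC1=O | intermediate
20 | syn-aldol adduct (12S,13R), C15 nitrile | C=C1CC(O[Si](C)(C)C(C)(C)C)=C2C(C)(C)C[C@H](Cl)C[C@]2(C)[C@H]1C[C@H](O)[C@@H](CC#N)C(=O)N3[C@H](Cc4ccccc4)COC3=O | intermediate
21 | C15 primary amide of 20 | C=C1CC(O[Si](C)(C)C(C)(C)C)=C2C(C)(C)C[C@H](Cl)C[C@]2(C)[C@H]1C[C@H](O)[C@@H](CC(N)=O)C(=O)N3[C@H](Cc4ccccc4)COC3=O | intermediate
22 | C5=C6 TBS enol ether of haterumaimide G | C=C1CC(O[Si](C)(C)C(C)(C)C)=C2C(C)(C)C[C@H](Cl)C[C@]2(C)[C@H]1C[C@H](O)[C@H]3CC(=O)NC3=O | intermediate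
23 | haterumaimide G | C=C1CC(=O)[C@H]2C(C)(C)C[C@H](Cl)C[C@]2(C)[C@H]1C[C@H](O)[C@H]1CC(=O)NC1=O | target

## Step count and least certain steps

Total step count: 14. Longest linear sequence: 13 (steps 1–10 and 12–14). Step 11 is a one-step side branch.

**Step 7 (key step).**
- *What may go wrong:* The first bond (C7–C8) should form easily. The danger is that closure of the second bond at the fully substituted C10 lags far behind. The open intermediate could then be drained by silyl transfer or by closure onto C6. If the mixture has to be warmed, exo and facial discrimination could also erode.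
- *Fallback:* take C9 out of the cycloaddition. From 8, a thermal concerted Diels–Alder reaction with the linear, slimmer ethyl but-2-ynoate (toluene, sealed tube) would give the cyclohexadiene ester ethyl (7S,8aS)-4-(tert-butyldimethylsilyloxy)-7-chloro-2,5,5,8a-tetramethyl-3,5,6,7,8,8a-hexahydronaphthalene-1-carboxylate F1, in which only C10 is set. LDA would then remove a proton from the C17 methyl, which is cis to the ester. Kinetic protonation of the dienolate at C9 from the α face, opposite C20, moves the double bond to C8=C17 and sets C9. This comes back to the route at 10.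

**Step 3.**
- *What may go wrong:* The axial oxyphosphonium group has two antiperiplanar axial hydrogens, so E2 loss can compete with substitution. Chloride–chloride exchange could erode the configuration.
- *Fallback:* carry out the substitution one stage earlier, on allylic alcohol 2. There the carbinol carbon is activated for SN2, while ionisation and SN2′ attack are both disfavoured by the electron-poor enone. An Appel reaction would give (S)-4-chloro-2,6,6-trimethylcyclohex-2-en-1-one F2. Conjugate reduction with L-Selectride leads directly to enolate 5, which is triflated in the same flask, so the route is rejoined at 6.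

**Step 5.**
- *What may go wrong:* CO insertion and transmetalation at the hindered tetrasubstituted alkenylpalladium centre may be slow. Direct methyl transfer or reduction of the triflate could then take over.
- *Fallback:* form the C5–C6 bond by 1,2-addition. From 4, ethynylmagnesium bromide with CeCl3 would give 4-chloro-1-ethynyl-2,2,6-trimethylcyclohexan-1-ol F3; the carbinol configuration is irrelevant. A Rupe rearrangement (HCO2H, heat) dehydrates toward C6 and hydrates the alkyne. This comes back to the route at 7.

**Step 13.**
- *What may go wrong:* The free C12 hydroxyl may add to the metal-activated nitrile, with loss of nitrogen on hydrolysis. The N-acylation may be sluggish, and long heating invites retro-aldol cleavage.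
- *Fallback:* bring in the nitrogen last. Acylation of 15 with methyl 4-chloro-4-oxobutanoate would give methyl (R)-4-(4-benzyl-2-oxooxazolidin-3-yl)-4-oxobutanoate F4. The same boron aldol reaction with 14 would give the syn adduct with a C15 methyl ester F5. Ammonia in methanol then effects ammonolysis and ring closure. The possible orders of events (lactonisation, attack at C15 or at C16) all converge on the imide, so the route is rejoined at 22.

**Step 14.**
- *What may go wrong:* Enolisation of the freshly released ketone toward C7 by fluoride or acetate would move the C8=C17 bond into conjugation. Protonation of C5 from the β face is less likely.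
- *Fallback:* correct the migration instead of avoiding it. From 22, unbuffered fluoride would drive the migration to completion and give the conjugated 7-en-6-one isomer F6. Excess KHMDS, after deprotonation of N–H and O–H, forms the extended dienolate through the unhindered C17 methyl. Kinetic protonation at C7 at low temperature (deconjugative protonation) comes back to the route at 23.

## Further compounds

F1 | step 7 | ethyl (7S,8aS)-4-(tert-butyldimethylsilyloxy)-7-chloro-2,5,5,8a-tetramethyl-3,5,6,7,8,8a-hexahydronaphthalene-1-carboxylate | CC=1CC(O[Si](C)(C)C(C)(C)C)=C2C(C)(C)C[C@H](Cl)C[C@]2(C)C=1C(=O)OCC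
F2 | step 3 | (S)-4-chloro-2,6,6-trimethylcyclohex-2-en-1-one | CC1=C[C@@H](Cl)CC(C)(C)C1=O
F3 | step 5 | (4R,6S)-4-chloro-1-ethynyl-2,2,6-trimethylcyclohexan-1-ol (C1 not defined) | C[C@H]1C[C@@H](Cl)CC(C)(C)C1(O)C#C
F4 | step 13 | methyl (R)-4-(4-benzyl-2-oxooxazolidin-3-yl)-4-oxobutanoate | COC(=O)CCC(=O)N1[C@H](Cc2ccccc2)COC1=O
F5 | step 13 | syn-aldol adduct (12S,13R) with C15 methyl ester | C=C1CC(O[Si](C)(C)C(C)(C)C)=C2C(C)(C)C[C@H](Cl)C[C@]2(C)[C@H]1C[C@H](O)[C@@H](CC(=O)OC)C(=O)N3[C@H](Cc4ccccc4)COC3=O
F6 | step 14 | conjugated 7-en-6-one isomer of haterumaimide G | CC1=CC(=O)[C@H]2C(C)(C)C[C@H](Cl)C[C@]2(C)[C@H]1C[C@H](O)[C@H]1CC(=O)NC1=O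
A1 | alternative 1 | (+)-sclareolide | C[C@@]12CC[C@H]3C(C)(C)CCC[C@]3(C)[C@H]1CC(=O)O2
A2 | alternative 1 | 2α-chlorosclareolide | C[C@@]12CC[C@H]3C(C)(C)C[C@H](Cl)C[C@]3(C)[C@H]1CC(=O)O2
A3 | alternative 2 | acyclic (R)-chloro trienone allylsilane with C12 dimethyl acetal | CC(C)=C[C@H](Cl)C/C(C)=C/C(=O)C/C(C[Si](C)(C)C)=C/CC(OC)OC
A4 | alternative 3 | 3-allyl-4-(2,2-dimethoxyethyl)-3-methyl-5-methylidene-2-(propan-2-ylidene)cyclohexan-1-one, configured as C9 and C10 of 23 | C=CC[C@@]1(C)C(=C(C)C)C(=O)CC(=C)[C@@H]1CC(OC)OC
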